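**Retrosynthetic overview**

1. The target comes from hydrogenolysis of a tetrabenzyl depside. Its ring A 2-OMe and 4-OBn groups come from regioselective alkylation of a depside carrying a free ring A 2,4-dihydroxybenzoate.
2. Ring A is the only ring built (ring B is carried intact from 5-propylresorcinol). It is closed by an aldol condensation of a 3,5,7-trioxodecanoyl chain held as an ester on the ring B C3 oxygen: chain C2 to chain C7 becomes ring A C1–C6.
3. The aryl triketo ester comes from the ring B 3-phenol and an acylketene released from a diketo-dioxinone, itself made from the trimethyl-dioxinone, acetyl chloride and a butanoyl Weinreb amide.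
4. The ring B phenol comes from divarinol dibenzyl ether by C2 lithiation–borylation–oxidation, then bromination and bromine–lithium exchange with benzyloxycarbonylation.
5. Feature: ring A is a tetraketide (divaric acid) unit, so the bond from its carboxyl-bearing C1 to its propyl-bearing C6 is an aldol bond. The ester carbonyl that ends up flanked by four ortho substituents (ring A C2–O and C6-propyl, ring B C2–O and C4–O) can be attached to ring B O3 while it is still an unhindered open-chain β-keto ester.

Key step: step 11

Remark: the target has no stereocentre. The 1,3-dicarbonyl compounds are drawn as keto tautomers although they should exist largely as enols, and the aldol adduct 25 is a transient mixture of stereoisomers whose stereocentres vanish on aromatization.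

**Ring B phenol**

Step 1
Reactants: 1 5-propylbenzene-1,3-diol; 2 benzyl bromide
Product: 3 1,3-bis(benzyloxy)-5-propylbenzene
Conditions: BnBr (2.3 equiv), K2CO3, DMF, rt to 60 °C
Reagents that add atoms: benzyl bromide (2), BrCc1ccccc1
Why: Williamson ether synthesis, in which both resorcinol phenoxides are O-alkylated by the reactive benzylic bromide.

Step 2
Reactants: 3 1,3-bis(benzyloxy)-5-propylbenzene
Product: 6 2,6-bis(benzyloxy)-4-propylphenol, via aryllithium 4 (not isolated), via dimethyl arylboronate 5 (not isolated)
Conditions: n-BuLi, THF, 0 °C to rt; B(OMe)3, −78 °C to rt; 30% H2O2, aq. NaOH, 0 °C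
Reagents that add atoms: hydrogen peroxide, OO; n-butyllithium, [Li]CCCC, and trimethyl borate, COB(OC)OC, leave atoms only in 4 and 5
Why: Directed ortho-metalation removes the ring proton flanked by both benzyloxy groups, and borate trapping followed by boronate oxidation (C–B to C–O migration) should give the central phenol with its two neighbours already differentiated as benzyl ethers.

Step 3
Reactants: 6 2,6-bis(benzyloxy)-4-propylphenol
Product: 7 [2,6-bis(benzyloxy)-4-propylphenoxy](tert-butyl)dimethylsilane
Conditions: TBSCl, imidazole, DMF, rt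
Reagents that add atoms: tert-butyldimethylsilyl chloride, CC(C)(C)[Si](C)(C)Cl
Why: Imidazole-promoted silylation of the phenol installs a group that should survive NBS and n-BuLi at −78 °C and later leave with fluoride without touching the benzyl groups.

Step 4
Reactants: 7 [2,6-bis(benzyloxy)-4-propylphenoxy](tert-butyl)dimethylsilane
Product: 8 [2,6-bis(benzyloxy)-3-bromo-4-propylphenoxy](tert-butyl)dimethylsilane
Conditions: NBS (1.05 equiv), MeCN, 0 °C to rt
Reagents that add atoms: N-bromosuccinimide, O=C1CCC(=O)N1Br
Why: Electrophilic aromatic bromination, where the only two free ring positions are equivalent by symmetry and each is ortho to one benzyloxy group and para to the other, so one equivalent of NBS should give a single monobromide.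

Step 5
Reactants: 8 [2,6-bis(benzyloxy)-3-bromo-4-propylphenoxy](tert-butyl)dimethylsilane; 9 benzyl chloroformate
Product: 11 benzyl 2,4-bis(benzyloxy)-3-[(tert-butyldimethylsilyl)oxy]-6-propylbenzoate, via aryllithium 10 (not isolated)
Conditions: n-BuLi, THF, −78 °C; cannulated into ClCO2Bn (2 equiv), THF, −78 °C
Reagents that add atoms: benzyl chloroformate (9), O=C(Cl)OCc1ccccc1; n-butyllithium, [Li]CCCC, leaves lithium only in 10
Why: Bromine–lithium exchange at −78 °C is faster than benzylic deprotonation, and inverse addition to excess chloroformate (acyl substitution) should stop at the ester because its two ortho substituents block a second addition.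

Step 6
Reactants: 11 benzyl 2,4-bis(benzyloxy)-3-[(tert-butyldimethylsilyl)oxy]-6-propylbenzoate
Product: 12 benzyl 2,4-bis(benzyloxy)-3-hydroxy-6-propylbenzoate
Conditions: Bu4NF, AcOH, THF, 0 °C
Reagents that add atoms: none
Why: Fluoride-induced desilylation buffered with acetic acid should free only the 3-hydroxyl and leave the benzyl ethers and the hindered benzyl ester intact.

**Diketo-dioxinone**

Step 7
Reactants: 13 2,2,6-trimethyl-4H-1,3-dioxin-4-one; 14 acetyl chloride
Product: 16 2,2-dimethyl-6-(2-oxopropyl)-4H-1,3-dioxin-4-one, via lithium dienolate 15 (not isolated)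
Conditions: 13 (2 equiv), LiN(SiMe3)2 (2 equiv), THF, −78 °C; AcCl (1 equiv), −78 °C; aq. HCl
Reagents that add atoms: acetyl chloride (14), CC(Cl)=O; LiN(SiMe3)2, [Li]N([Si](C)(C)C)[Si](C)(C)C, leaves lithium only in 15
Why: Vinylogous Claisen-type C-acylation of the dioxinone dienolate at its γ-carbon, with the second equivalent of dienolate absorbing the proton of the more acidic product.

Step 8
Reactants: 17 butanoyl chloride; 18 N,O-dimethylhydroxylamine hydrochloride
Product: 19 N-methoxy-N-methylbutanamide
Conditions: Et3N (2.2 equiv), CH2Cl2, 0 °C to rt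
Reagents that add atoms: N,O-dimethylhydroxylamine hydrochloride (18), CNOC.Cl
Why: Schotten–Baumann-type N-acylation of the hydroxylamine gives the Weinreb amide.

Step 9
Reactants: 16 2,2-dimethyl-6-(2-oxopropyl)-4H-1,3-dioxin-4-one; 19 N-methoxy-N-methylbutanamide
Product: 22 6-(2,4-dioxoheptyl)-2,2-dimethyl-4H-1,3-dioxin-4-one, via dilithium dianion 20 (not isolated), via chelated tetrahedral adduct 21 (not isolated)
Conditions: LiN(i-Pr)2 (2.1 equiv), THF, −78 °C; 19, −78 to 0 °C; 1 M HCl
Reagents that add atoms: N-methoxy-N-methylbutanamide (19), CCCC(=O)N(C)OC; LiN(i-Pr)2, [Li]N(C(C)C)C(C)C, leaves lithium only in 20 and 21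
Why: Claisen-type acylation of the dianion at its terminal, most nucleophilic carbon, where the Weinreb amide stops at the chelated adduct so that neither over-addition nor proton transfer from a 1,3-diketone product consumes the dianion.

**Union, key step and endgame**

Step 10
Reactants: 22 6-(2,4-dioxoheptyl)-2,2-dimethyl-4H-1,3-dioxin-4-one; 12 benzyl 2,4-bis(benzyloxy)-3-hydroxy-6-propylbenzoate
Product: 24 benzyl 2,4-bis(benzyloxy)-6-propyl-3-[(3,5,7-trioxodecanoyl)oxy]benzoate, via acylketene 23 (not isolated)
Conditions: 22 (1.5 equiv) added over 1 h to 12, toluene, 110 °C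
Reagents that add atoms: none
Why: Retro-hetero-Diels–Alder loss of acetone releases the acylketene, and addition of the phenol to its unhindered ketene carbon (acylketene trapping) forms the depside C–O bond without acyl substitution at a congested benzoyl carbon.

Step 11
Reactants: 24 benzyl 2,4-bis(benzyloxy)-6-propyl-3-[(3,5,7-trioxodecanoyl)oxy]benzoate
Product: 26 benzyl 2,4-bis(benzyloxy)-3-[(2,4-dihydroxy-6-propylbenzoyl)oxy]-6-propylbenzoate, via cyclic aldol adduct 25 (not isolated)
Conditions: Et3N (5 equiv), CH2Cl2, 0 °C to rt; then HCl (4 M in dioxane), rt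
Reagents that add atoms: none
Why: Triethylamine reversibly deprotonates chain C2 between the aryl ester and the C3 ketone, and this enolate adds to the C7 ketone to form the C2–C7 bond that becomes ring A C1–C6; acid then eliminates water from the tertiary aldol 25 and the C3 and C5 carbonyls enolize, so aromatization drives the sequence forward. The closest known reaction type is the base-mediated aldol aromatization of 3,5,7-triketo esters made by acylketene trapping, which gives 6-alkyl-2,4-dihydroxybenzoates. Ring A closes in a 6-(enolexo)-exo-trig mode. No stereocentre is set, since the two stereocentres of 25 are lost on dehydration and enolization. The step needs chemoselectivity for the C2-to-C7 aldol over attack of C6 (Claisen closure) or of the C5 enol oxygen (pyranone formation) on the aryl ester carbonyl, either of which would expel the ring B phenoxide. A weak, non-nucleophilic amine in an aprotic solvent at or below room temperature, the absence of any alcohol or alkoxide, and the two ortho benzyloxy groups that flank the ester oxygen and screen its carbonyl should keep the ester intact while the unhindered C7 ketone reacts.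

Step 12
Reactants: 26 benzyl 2,4-bis(benzyloxy)-3-[(2,4-dihydroxy-6-propylbenzoyl)oxy]-6-propylbenzoate; 2 benzyl bromide
Product: 27 benzyl 2,4-bis(benzyloxy)-3-{[4-(benzyloxy)-2-hydroxy-6-propylbenzoyl]oxy}-6-propylbenzoate
Conditions: BnBr (1.1 equiv), K2CO3, acetone, rt
Reagents that add atoms: benzyl bromide (2), BrCc1ccccc1
Why: Williamson etherification should be selective for the ring A 4-hydroxyl, which is more acidic and not hydrogen-bonded, over the 2-hydroxyl chelated to the ester carbonyl.

Step 13
Reactants: 27 benzyl 2,4-bis(benzyloxy)-3-{[4-(benzyloxy)-2-hydroxy-6-propylbenzoyl]oxy}-6-propylbenzoate; 28 iodomethane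
Product: 29 benzyl 2,4-bis(benzyloxy)-3-{[4-(benzyloxy)-2-methoxy-6-propylbenzoyl]oxy}-6-propylbenzoate
Conditions: MeI (5 equiv), K2CO3, DMF, 40 °C
Reagents that add atoms: iodomethane (28), CI
Why: Williamson O-methylation of the one remaining phenol, whose hydrogen bond is overcome in DMF with excess MeI while the doubly ortho-substituted aryl ester resists carbonate.

Step 14
Reactants: 29 benzyl 2,4-bis(benzyloxy)-3-{[4-(benzyloxy)-2-methoxy-6-propylbenzoyl]oxy}-6-propylbenzoate
Product: 30 2,4-dihydroxy-3-[(4-hydroxy-2-methoxy-6-propylbenzoyl)oxy]-6-propylbenzoic acid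
Conditions: H2 (1 atm), 10% Pd/C, EtOAc, rt
Reagents that add atoms: none
Why: Catalytic hydrogenolysis cleaves the three benzyl ethers and the benzyl ester, while the diaryl ester, the methyl ether and the arenes are inert at room temperature and the hindered acyl group should not migrate under neutral conditions.

**Compound list**

1 | 5-propylbenzene-1,3-diol (divarinol) | CCCc1cc(O)cc(O)c1 | starting material
2 | benzyl bromide | BrCc1ccccc1 | starting material
3 | 1,3-bis(benzyloxy)-5-propylbenzene | CCCc1cc(OCc2ccccc2)cc(OCc2ccccc2)c1 | intermediate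
4 | [2,6-bis(benzyloxy)-4-propylphenyl]lithium (not isolated) | CCCc1cc(OCc2ccccc2)c([Li])c(OCc2ccccc2)c1 | intermediate
5 | dimethyl [2,6-bis(benzyloxy)-4-propylphenyl]boronate (not isolated) | CCCc1cc(OCc2ccccc2)c(B(OC)OC)c(OCc2ccccc2)c1 | intermediate
6 | 2,6-bis(benzyloxy)-4-propylphenol | CCCc1cc(OCc2ccccc2)c(O)c(OCc2ccccc2)c1 | intermediate
7 | [2,6-bis(benzyloxy)-4-propylphenoxy](tert-butyl)dimethylsilane | CCCc1cc(OCc2ccccc2)c(O[Si](C)(C)C(C)(C)C)c(OCc2ccccc2)c1 | intermediate
8 | [2,6-bis(benzyloxy)-3-bromo-4-propylphenoxy](tert-butyl)dimethylsilane | CCCc1cc(OCc2ccccc2)c(O[Si](C)(C)C(C)(C)C)c(OCc2ccccc2)c1Br | intermediate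
9 | benzyl chloroformate | O=C(Cl)OCc1ccccc1 | starting material
10 | [2,4-bis(benzyloxy)-3-(tert-butyldimethylsilyloxy)-6-propylphenyl]lithium (not isolated) | CCCc1cc(OCc2ccccc2)c(O[Si](C)(C)C(C)(C)C)c(OCc2ccccc2)c1[Li] | intermediate
11 | benzyl 2,4-bis(benzyloxy)-3-[(tert-butyldimethylsilyl)oxy]-6-propylbenzoate | CCCc1cc(OCc2ccccc2)c(O[Si](C)(C)C(C)(C)C)c(OCc2ccccc2)c1C(=O)OCc1ccccc1 | intermediate
12 | benzyl 2,4-bis(benzyloxy)-3-hydroxy-6-propylbenzoate | CCCc1cc(OCc2ccccc2)c(O)c(OCc2ccccc2)c1C(=O)OCc1ccccc1 | intermediate
13 | 2,2,6-trimethyl-4H-1,3-dioxin-4-one | CC1=CC(=O)OC(C)(C)O1 | starting material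
14 | acetyl chloride | CC(Cl)=O | starting material
15 | lithium 2,2-dimethyl-6-methylidene-6H-1,3-dioxin-4-olate (not isolated) | C=C1C=C(O[Li])OC(C)(C)O1 | intermediate
16 | 2,2-dimethyl-6-(2-oxopropyl)-4H-1,3-dioxin-4-one | CC(=O)CC1=CC(=O)OC(C)(C)O1 | intermediate
17 | butanoyl chloride | CCCC(=O)Cl | starting material
18 | N,O-dimethylhydroxylamine hydrochloride | CNOC.Cl | starting material
19 | N-methoxy-N-methylbutanamide | CCCC(=O)N(C)OC | intermediate
20 | dilithium dianion of 16 (dienolate and terminal enolate; not isolated) | C=C(O[Li])C=C1C=C(O[Li])OC(C)(C)O1 | intermediate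
21 | lithium-chelated tetrahedral adduct of 20 with 19 (not isolated) | CCCC(O[Li])(N(C)OC)CC(=O)C=C1C=C(O[Li])OC(C)(C)O1 | intermediate
22 | 6-(2,4-dioxoheptyl)-2,2-dimethyl-4H-1,3-dioxin-4-one | CCCC(=O)CC(=O)CC1=CC(=O)OC(C)(C)O1 | intermediate
23 | 3,5,7-trioxodec-1-en-1-one (acylketene; not isolated) | CCCC(=O)CC(=O)CC(=O)C=C=O | intermediate
24 | benzyl 2,4-bis(benzyloxy)-6-propyl-3-[(3,5,7-trioxodecanoyl)oxy]benzoate | CCCC(=O)CC(=O)CC(=O)CC(=O)Oc1c(OCc2ccccc2)cc(CCC)c(C(=O)OCc2ccccc2)c1OCc1ccccc1 | intermediate
25 | benzyl 2,4-bis(benzyloxy)-3-[(2-hydroxy-4,6-dioxo-2-propylcyclohexane-1-carbonyl)oxy]-6-propylbenzoate (stereoisomer mixture; not isolated) | CCCC1(O)CC(=O)CC(=O)C1C(=O)Oc1c(OCc2ccccc2)cc(CCC)c(C(=O)OCc2ccccc2)c1OCc1ccccc1 | intermediate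
26 | benzyl 2,4-bis(benzyloxy)-3-[(2,4-dihydroxy-6-propylbenzoyl)oxy]-6-propylbenzoate | CCCc1cc(O)cc(O)c1C(=O)Oc1c(OCc2ccccc2)cc(CCC)c(C(=O)OCc2ccccc2)c1OCc1ccccc1 | intermediate
27 | benzyl 2,4-bis(benzyloxy)-3-{[4-(benzyloxy)-2-hydroxy-6-propylbenzoyl]oxy}-6-propylbenzoate | CCCc1cc(OCc2ccccc2)cc(O)c1C(=O)Oc1c(OCc2ccccc2)cc(CCC)c(C(=O)OCc2ccccc2)c1OCc1ccccc1 | intermediate
28 | iodomethane | CI | starting material
29 | benzyl 2,4-bis(benzyloxy)-3-{[4-(benzyloxy)-2-methoxy-6-propylbenzoyl]oxy}-6-propylbenzoate | CCCc1cc(OCc2ccccc2)cc(OC)c1C(=O)Oc1c(OCc2ccccc2)cc(CCC)c(C(=O)OCc2ccccc2)c1OCc1ccccc1 | intermediate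
30 | 2,4-dihydroxy-3-[(4-hydroxy-2-methoxy-6-propylbenzoyl)oxy]-6-propylbenzoic acid (CNP0482898.0) | CCCc1cc(O)cc(OC)c1C(=O)Oc1c(O)cc(CCC)c(C(=O)O)c1O | target

**Step count**

Total: 14 steps. Longest linear sequence: 11 steps (steps 1–6, then 10–14); steps 7–9 form the side branch.

**Steps most likely to fail**

1. Step 11. Attack on the aryl ester carbonyl may outrun the aldol: Claisen closure from C6, lactonization through the C5 enol oxygen, or reversal to the acylketene, each with loss of the ring B phenoxide. The fallback completes ring A on a simple ester and makes the depside bond afterwards by acyl transfer. It sets out from 22. Thermolysis in toluene at 110 °C with allyl alcohol should give allyl 3,5,7-trioxodecanoate F1. Et3N in CH2Cl2, then HCl in dioxane, should aromatize it to allyl 2,4-dihydroxy-6-propylbenzoate F2. BnBr and K2CO3 in acetone should give allyl 4-(benzyloxy)-2-hydroxy-6-propylbenzoate F3, and MeI and K2CO3 in DMF should give allyl 4-(benzyloxy)-2-methoxy-6-propylbenzoate F4. Pd(PPh3)4 with morpholine in THF should free 4-(benzyloxy)-2-methoxy-6-propylbenzoic acid F5. Trifluoroacetic anhydride in toluene should convert F5 into 4-(benzyloxy)-2-methoxy-6-propylbenzoic trifluoroacetic anhydride F6, which acylates phenol 12 by way of its stabilized acylium ion. This gives 29, where the route is rejoined before step 14.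

2. Step 10. Unimolecular cyclization of the acylketene through its enolized C5 carbonyl, or thermal reversal of the phenol addition at 110 °C, may outpace capture by the hindered, weakly nucleophilic phenol. The fallback changes the acyl donor to a thioester that is activated at room temperature by a thiophilic silver salt. It sets out from 22. Thermolysis in toluene at 110 °C with 2-methylpropane-2-thiol, an unhindered and strongly nucleophilic trap, should give S-tert-butyl 3,5,7-trioxodecanethioate F7. F7 and phenol 12 with AgOCOCF3 (silver trifluoroacetate) in THF at room temperature should then give 24, where the route is rejoined before step 11.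

3. Step 9. Proton transfer to the dianion, or sluggish addition to the Weinreb amide, may leave the acylation incomplete and return 16. The fallback forms the C–C bond by aldol addition to an aldehyde and then adjusts the oxidation level. It sets out from 16. The dianion 20 (LiN(i-Pr)2, THF, −78 °C) with butanal should give racemic 6-(4-hydroxy-2-oxoheptyl)-2,2-dimethyl-4H-1,3-dioxin-4-one F8. Dess–Martin periodinane in CH2Cl2 should oxidize F8 to 22, where the route is rejoined before step 10.

**Further compounds**

F1 | step 11 | allyl 3,5,7-trioxodecanoate | CCCC(=O)CC(=O)CC(=O)CC(=O)OCC=C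
F2 | step 11 | allyl 2,4-dihydroxy-6-propylbenzoate | CCCc1cc(O)cc(O)c1C(=O)OCC=C
F3 | step 11 | allyl 4-(benzyloxy)-2-hydroxy-6-propylbenzoate | CCCc1cc(OCc2ccccc2)cc(O)c1C(=O)OCC=C
F4 | step 11 | allyl 4-(benzyloxy)-2-methoxy-6-propylbenzoate | CCCc1cc(OCc2ccccc2)cc(OC)c1C(=O)OCC=C
F5 | step 11 | 4-(benzyloxy)-2-methoxy-6-propylbenzoic acid | CCCc1cc(OCc2ccccc2)cc(OC)c1C(=O)O
F6 | step 11 | 4-(benzyloxy)-2-methoxy-6-propylbenzoic trifluoroacetic anhydride | CCCc1cc(OCc2ccccc2)cc(OC)c1C(=O)OC(=O)C(F)(F)F
F7 | step 10 | S-tert-butyl 3,5,7-trioxodecanethioate | CCCC(=O)CC(=O)CC(=O)CC(=O)SC(C)(C)C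
F8 | step 9 | 6-(4-hydroxy-2-oxoheptyl)-2,2-dimethyl-4H-1,3-dioxin-4-one | CCCC(O)CC(=O)CC1=CC(=O)OC(C)(C)O1
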